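**Plan**

- Cuts, in retrosynthetic order: the four benzyl ethers and the C–B bond that masks the 4'-hydroxyl; the acyl–aryl bond C4–C4a of ring C of the flavanone; the ether bond O1–C2; then, on the achiral half, the MOM group, the pyranone ring of the apigenin unit (by way of a chalcone) and the diaryl ether bond between C6 and the apigenin B ring.
- Enabling feature: in ring A the ether oxygen O1 (on C8a) and the aryloxy oxygen on C6 are para and are flanked symmetrically by the oxygens on C5 and C7. With C4–C4a cut, ring A is a 2-aryloxyphloroglucinol triether with a local mirror plane through C8a and C6. C4a and C8 are then equivalent, each ortho, ortho and para to three oxygens, so acylation can only give the 6-O-linked skeleton.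
- Forward order: para-quinone, hydroquinone, diaryl ether (SNAr), apigenin pyranone ring (chalcone, oxidative closure), aryl alkyl ether (Mitsunobu), ring C of the flavanone (acylation of ring A), unmasking.
- Stereochemistry: C2 comes from RuCl2[(S)-BINAP] hydrogenation of a β-keto ester (R carbinol) and is inverted to S in the Mitsunobu step. The 4-hydroxyphenyl group is carried as its pinacol boronate so that the benzylic C2–O bond cannot ionize during etherification and acylation; boron is exchanged for oxygen after ring closure.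

Key step: step 12

Remark: RuCl2[(S)-BINAP] is taken to give the (R)-carbinol from the aryl β-keto ester, as it does from ethyl benzoylacetate; should the sense be the opposite, the (R)-ligand is used.

**Step 1**
Reactants: 1 3,5-bis(benzyloxy)phenol
Product: 2 2,6-bis(benzyloxy)-1,4-benzoquinone
Conditions: (KSO3)2NO (2.2 equiv), KH2PO4 buffer, acetone/H2O, 0 °C → rt
Reagents that add atoms: potassium nitrosodisulfonate, [K+].[K+].[O]N(S(=O)(=O)[O-])S(=O)(=O)[O-]
Why: Teuber oxidation, in which one nitroxyl radical removes the phenolic hydrogen and a second adds at the free para carbon between the benzyloxy groups, should give the para-quinone after loss of imidodisulfonate, as 3,5-dimethoxyphenol does.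

**Step 2**
Reactants: 2 2,6-bis(benzyloxy)-1,4-benzoquinone
Product: 3 2,6-bis(benzyloxy)benzene-1,4-diol
Conditions: Na2S2O4, THF/H2O, rt, under N2; used directly
Reagents that add atoms: none
Why: Dithionite reduction of a quinone to its hydroquinone is a two-electron, two-proton transfer that leaves benzyl ethers untouched.

**Step 3**
Reactants: 3 2,6-bis(benzyloxy)benzene-1,4-diol
Product: 4 2,6-bis(benzyloxy)-4-(methoxymethoxy)phenol
Conditions: MOMCl (1.05 equiv), i-Pr2NEt, CH2Cl2, 0 °C, under N2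
Reagents that add atoms: chloromethyl methyl ether, COCCl
Why: O-alkylation should take place at the hydroxyl flanked by two hydrogens, because the other hydroxyl is shielded by, and hydrogen-bonded to, two ortho benzyloxy groups.

**Step 4**
Reactants: 4 2,6-bis(benzyloxy)-4-(methoxymethoxy)phenol; 5 4-fluorobenzaldehyde
Product: 6 4-[2,6-bis(benzyloxy)-4-(methoxymethoxy)phenoxy]benzaldehyde
Conditions: K2CO3, DMF, 110 °C
Reagents that add atoms: none
Why: SNAr by addition–elimination, in which the para formyl group activates fluoride displacement by the hindered phenoxide as known for 2,6-dimethoxyphenol, should give the diaryl ether while the acetal and benzyl ethers are stable to carbonate.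

**Step 5**
Reactants: 6 4-[2,6-bis(benzyloxy)-4-(methoxymethoxy)phenoxy]benzaldehyde; 7 1-[2,4-bis(benzyloxy)-6-hydroxyphenyl]ethanone
Product: 8 (E)-1-[2,4-bis(benzyloxy)-6-hydroxyphenyl]-3-{4-[2,6-bis(benzyloxy)-4-(methoxymethoxy)phenoxy]phenyl}prop-2-en-1-one
Conditions: KOH (50% aq), EtOH/THF, rt
Reagents that add atoms: none
Why: Claisen–Schmidt condensation of the methyl ketone enolate with the non-enolizable aldehyde, followed by E1cB dehydration, should give the (E)-2'-hydroxychalcone.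

**Step 6**
Reactants: 8 (E)-1-[2,4-bis(benzyloxy)-6-hydroxyphenyl]-3-{4-[2,6-bis(benzyloxy)-4-(methoxymethoxy)phenoxy]phenyl}prop-2-en-1-one
Product: 9 5,7-bis(benzyloxy)-2-{4-[2,6-bis(benzyloxy)-4-(methoxymethoxy)phenoxy]phenyl}-4H-chromen-4-one
Conditions: I2 (10 mol%), DMSO, 125 °C
Reagents that add atoms: none
Why: Iodine-catalysed oxidative cyclization of a 2'-hydroxychalcone (oxa-Michael closure, α-iodination, loss of HI, DMSO as terminal oxidant) is the standard route to 5,7-dialkoxyflavones and should close the apigenin pyranone ring.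

**Step 7**
Reactants: 9 5,7-bis(benzyloxy)-2-{4-[2,6-bis(benzyloxy)-4-(methoxymethoxy)phenoxy]phenyl}-4H-chromen-4-one
Product: 10 5,7-bis(benzyloxy)-2-{4-[2,6-bis(benzyloxy)-4-hydroxyphenoxy]phenyl}-4H-chromen-4-one
Conditions: conc. HCl (cat.), MeOH/THF, 45 °C
Reagents that add atoms: none
Why: Acid-catalysed acetal exchange should remove the MOM group as dimethoxymethane while the benzyl aryl ethers, the diaryl ether and the flavone survive dilute acid.

**Step 8**
Reactants: 11 ethyl 3-(4-bromophenyl)-3-oxopropanoate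
Product: 12 ethyl (3R)-3-(4-bromophenyl)-3-hydroxypropanoate
Conditions: H2 (50 atm), RuCl2[(S)-BINAP] (0.5 mol%), EtOH, 60 °C
Reagents that add atoms: none
Why: Noyori asymmetric hydrogenation of the chelated β-keto ester on the face dictated by the (S)-BINAP ligand should set the (R)-carbinol, and the aryl bromide is inert to the ruthenium hydride.

**Step 9**
Reactants: 12 ethyl (3R)-3-(4-bromophenyl)-3-hydroxypropanoate
Product: 13 ethyl (3R)-3-hydroxy-3-[4-(4,4,5,5-tetramethyl-1,3,2-dioxaborolan-2-yl)phenyl]propanoate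
Conditions: B2pin2, Pd(dppf)Cl2 (3 mol%), KOAc, 1,4-dioxane, 85 °C
Reagents that add atoms: bis(pinacolato)diboron, CC1(C)OB(OC1(C)C)B1OC(C)(C)C(C)(C)O1
Why: Miyaura borylation (oxidative addition to zerovalent palladium, acetate-assisted transmetalation, reductive elimination) tolerates the free alcohol and the ester and does not touch the stereocenter.

**Step 10**
Reactants: 10 5,7-bis(benzyloxy)-2-{4-[2,6-bis(benzyloxy)-4-hydroxyphenoxy]phenyl}-4H-chromen-4-one; 13 ethyl (3R)-3-hydroxy-3-[4-(4,4,5,5-tetramethyl-1,3,2-dioxaborolan-2-yl)phenyl]propanoate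
Product: 14 ethyl (3S)-3-{3,5-bis(benzyloxy)-4-[4-(5,7-bis(benzyloxy)-4-oxo-4H-chromen-2-yl)phenoxy]phenoxy}-3-[4-(4,4,5,5-tetramethyl-1,3,2-dioxaborolan-2-yl)phenyl]propanoate
Conditions: PPh3, DIAD, THF, 0 °C → rt
Reagents that add atoms: none
Why: Mitsunobu etherification, in which the phenoxide of 10 displaces the alkoxyphosphonium group in an SN2 step with inversion, should turn (R) into (S), and the boron-substituted aryl group does not stabilize a benzylic cation, which should keep SN1 leakage as low as with 3-hydroxy-3-phenylpropanoates.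

**Step 11**
Reactants: 14 ethyl (3S)-3-{3,5-bis(benzyloxy)-4-[4-(5,7-bis(benzyloxy)-4-oxo-4H-chromen-2-yl)phenoxy]phenoxy}-3-[4-(4,4,5,5-tetramethyl-1,3,2-dioxaborolan-2-yl)phenyl]propanoate
Product: 15 (3S)-3-{3,5-bis(benzyloxy)-4-[4-(5,7-bis(benzyloxy)-4-oxo-4H-chromen-2-yl)phenoxy]phenoxy}-3-[4-(4,4,5,5-tetramethyl-1,3,2-dioxaborolan-2-yl)phenyl]propanoic acid
Conditions: LiOH·H2O, THF/H2O, 0 °C; then 0.5 M HCl to pH 4
Reagents that add atoms: lithium hydroxide, [Li+].[OH-]
Why: Saponification at the acyl carbon is faster than α-deprotonation, so β-elimination of the aryloxide should not compete at 0 °C, and the pinacol boronate is recovered from its hydroxide adduct on acidification.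

**Step 12**
Reactants: 15 (3S)-3-{3,5-bis(benzyloxy)-4-[4-(5,7-bis(benzyloxy)-4-oxo-4H-chromen-2-yl)phenoxy]phenoxy}-3-[4-(4,4,5,5-tetramethyl-1,3,2-dioxaborolan-2-yl)phenyl]propanoic acid
Product: 17 (2S)-5,7-bis(benzyloxy)-6-[4-(5,7-bis(benzyloxy)-4-oxo-4H-chromen-2-yl)phenoxy]-2-[4-(4,4,5,5-tetramethyl-1,3,2-dioxaborolan-2-yl)phenyl]-2,3-dihydro-4H-chromen-4-one, via mixed trifluoroacetic anhydride 16 (not isolated)
Conditions: (CF3CO)2O (1.5 equiv), CH2Cl2, −20 → 0 °C
Reagents that add atoms: none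
Why: The acid is converted in the flask into the mixed carboxylic–trifluoroacetic anhydride 16, whose acyl carbon (the future C4) is attacked by the ortho carbon of the tetraoxygenated ring (the future C4a) to give a Wheland intermediate that loses a proton and trifluoroacetate. The closest known reaction type is the trifluoroacetic anhydride-mediated intramolecular Friedel–Crafts acylation of 3-(3,5-dialkoxyphenoxy)propanoic acids to 5,7-dialkoxychroman-4-ones. Ring C is closed in a 6-exo-trig mode at the anhydride carbonyl, with O1–C2–C3 as the tether. No stereocenter is created; C2 is carried through unchanged, and its benzylic C–O bond should resist ionization by the trifluoroacetic acid released because the boron-substituted aryl group cannot stabilize a benzylic cation. The step needs site selectivity on ring A and chemoselectivity over seven other arenes: the two ortho carbons are related by the local mirror plane through C8a and C6 and give the same product, so no 8-aryloxy isomer can arise, and only these carbons are ortho, ortho and para to three ether oxygens and held within reach of the acyl group, whereas the apigenin rings are deactivated by their carbonyl and the benzyl and boronate rings are unactivated.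

**Step 13**
Reactants: 17 (2S)-5,7-bis(benzyloxy)-6-[4-(5,7-bis(benzyloxy)-4-oxo-4H-chromen-2-yl)phenoxy]-2-[4-(4,4,5,5-tetramethyl-1,3,2-dioxaborolan-2-yl)phenyl]-2,3-dihydro-4H-chromen-4-one
Product: 18 (2S)-5,7-bis(benzyloxy)-6-[4-(5,7-bis(benzyloxy)-4-oxo-4H-chromen-2-yl)phenoxy]-2-(4-hydroxyphenyl)-2,3-dihydro-4H-chromen-4-one
Conditions: H2O2 (30% aq), THF/phosphate buffer (pH 7), 0 °C → rt
Reagents that add atoms: hydrogen peroxide, OO
Why: Ipso-hydroxylation of the arylboronate (hydroperoxide addition to boron, 1,2-shift of the aryl group to oxygen, hydrolysis of the borate) at neutral pH should neither open the base-sensitive 5-alkoxyflavanone to its chalcone nor epimerize C2.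

**Step 14**
Reactants: 18 (2S)-5,7-bis(benzyloxy)-6-[4-(5,7-bis(benzyloxy)-4-oxo-4H-chromen-2-yl)phenoxy]-2-(4-hydroxyphenyl)-2,3-dihydro-4H-chromen-4-one
Product: 19 (2S)-5,7-dihydroxy-6-[4-(5,7-dihydroxy-4-oxo-4H-chromen-2-yl)phenoxy]-2-(4-hydroxyphenyl)-2,3-dihydro-4H-chromen-4-one (CNP0206535.1)
Conditions: H2 (1 atm), 10% Pd/C, EtOAc/THF, rt
Reagents that add atoms: none
Why: Hydrogenolysis of the four benzyl aryl ethers over Pd/C at one atmosphere is expected to be faster than reduction of the flavone C2=C3 bond or cleavage of the flavanone C2–O1 bond, and it is neutral, so C2 keeps its configuration.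

**Compound list**

1 | 3,5-bis(benzyloxy)phenol | Oc1cc(OCc2ccccc2)cc(OCc2ccccc2)c1 | starting material
2 | 2,6-bis(benzyloxy)-1,4-benzoquinone | O=C1C=C(OCc2ccccc2)C(=O)C(OCc2ccccc2)=C1 | intermediate
3 | 2,6-bis(benzyloxy)benzene-1,4-diol | Oc1cc(OCc2ccccc2)c(O)c(OCc2ccccc2)c1 | intermediate
4 | 2,6-bis(benzyloxy)-4-(methoxymethoxy)phenol | COCOc1cc(OCc2ccccc2)c(O)c(OCc2ccccc2)c1 | intermediate
5 | 4-fluorobenzaldehyde | O=Cc1ccc(F)cc1 | starting material
6 | 4-[2,6-bis(benzyloxy)-4-(methoxymethoxy)phenoxy]benzaldehyde | COCOc1cc(OCc2ccccc2)c(Oc2ccc(C=O)cc2)c(OCc2ccccc2)c1 | intermediate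
7 | 1-[2,4-bis(benzyloxy)-6-hydroxyphenyl]ethanone | CC(=O)c1c(O)cc(OCc2ccccc2)cc1OCc1ccccc1 | starting material
8 | (E)-1-[2,4-bis(benzyloxy)-6-hydroxyphenyl]-3-{4-[2,6-bis(benzyloxy)-4-(methoxymethoxy)phenoxy]phenyl}prop-2-en-1-one | COCOc1cc(OCc2ccccc2)c(Oc2ccc(/C=C/C(=O)c3c(O)cc(OCc4ccccc4)cc3OCc3ccccc3)cc2)c(OCc2ccccc2)c1 | intermediate
9 | 5,7-bis(benzyloxy)-2-{4-[2,6-bis(benzyloxy)-4-(methoxymethoxy)phenoxy]phenyl}-4H-chromen-4-one | COCOc1cc(OCc2ccccc2)c(Oc2ccc(-c3cc(=O)c4c(OCc5ccccc5)cc(OCc5ccccc5)cc4o3)cc2)c(OCc2ccccc2)c1 | intermediate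
10 | 5,7-bis(benzyloxy)-2-{4-[2,6-bis(benzyloxy)-4-hydroxyphenoxy]phenyl}-4H-chromen-4-one | Oc1cc(OCc2ccccc2)c(Oc2ccc(-c3cc(=O)c4c(OCc5ccccc5)cc(OCc5ccccc5)cc4o3)cc2)c(OCc2ccccc2)c1 | intermediate
11 | ethyl 3-(4-bromophenyl)-3-oxopropanoate | CCOC(=O)CC(=O)c1ccc(Br)cc1 | starting material
12 | ethyl (3R)-3-(4-bromophenyl)-3-hydroxypropanoate | CCOC(=O)C[C@@H](O)c1ccc(Br)cc1 | intermediate
13 | ethyl (3R)-3-hydroxy-3-[4-(4,4,5,5-tetramethyl-1,3,2-dioxaborolan-2-yl)phenyl]propanoate | CCOC(=O)C[C@@H](O)c1ccc(B2OC(C)(C)C(C)(C)O2)cc1 | intermediate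
14 | ethyl (3S)-3-{3,5-bis(benzyloxy)-4-[4-(5,7-bis(benzyloxy)-4-oxo-4H-chromen-2-yl)phenoxy]phenoxy}-3-[4-(4,4,5,5-tetramethyl-1,3,2-dioxaborolan-2-yl)phenyl]propanoate | CCOC(=O)C[C@@H](c1ccc(B2OC(C)(C)C(C)(C)O2)cc1)Oc1cc(OCc2ccccc2)c(Oc2ccc(-c3cc(=O)c4c(OCc5ccccc5)cc(OCc5ccccc5)cc4o3)cc2)c(OCc2ccccc2)c1 | intermediate
15 | (3S)-3-{3,5-bis(benzyloxy)-4-[4-(5,7-bis(benzyloxy)-4-oxo-4H-chromen-2-yl)phenoxy]phenoxy}-3-[4-(4,4,5,5-tetramethyl-1,3,2-dioxaborolan-2-yl)phenyl]propanoic acid | OC(=O)C[C@@H](c1ccc(B2OC(C)(C)C(C)(C)O2)cc1)Oc1cc(OCc2ccccc2)c(Oc2ccc(-c3cc(=O)c4c(OCc5ccccc5)cc(OCc5ccccc5)cc4o3)cc2)c(OCc2ccccc2)c1 | intermediate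
16 | mixed anhydride of acid 15 and trifluoroacetic acid, (3S) | O=C(OC(=O)C(F)(F)F)C[C@@H](c1ccc(B2OC(C)(C)C(C)(C)O2)cc1)Oc1cc(OCc2ccccc2)c(Oc2ccc(-c3cc(=O)c4c(OCc5ccccc5)cc(OCc5ccccc5)cc4o3)cc2)c(OCc2ccccc2)c1 | intermediate (not isolated)
17 | (2S)-5,7-bis(benzyloxy)-6-[4-(5,7-bis(benzyloxy)-4-oxo-4H-chromen-2-yl)phenoxy]-2-[4-(4,4,5,5-tetramethyl-1,3,2-dioxaborolan-2-yl)phenyl]-2,3-dihydro-4H-chromen-4-one | O=C1C[C@@H](c2ccc(B3OC(C)(C)C(C)(C)O3)cc2)Oc2cc(OCc3ccccc3)c(Oc3ccc(-c4cc(=O)c5c(OCc6ccccc6)cc(OCc6ccccc6)cc5o4)cc3)c(OCc3ccccc3)c21 | intermediate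
18 | (2S)-5,7-bis(benzyloxy)-6-[4-(5,7-bis(benzyloxy)-4-oxo-4H-chromen-2-yl)phenoxy]-2-(4-hydroxyphenyl)-2,3-dihydro-4H-chromen-4-one | O=C1C[C@@H](c2ccc(O)cc2)Oc2cc(OCc3ccccc3)c(Oc3ccc(-c4cc(=O)c5c(OCc6ccccc6)cc(OCc6ccccc6)cc5o4)cc3)c(OCc3ccccc3)c21 | intermediate
19 | (2S)-5,7-dihydroxy-6-[4-(5,7-dihydroxy-4-oxo-4H-chromen-2-yl)phenoxy]-2-(4-hydroxyphenyl)-2,3-dihydro-4H-chromen-4-one (CNP0206535.1) | O=C1C[C@@H](c2ccc(O)cc2)Oc2cc(O)c(Oc3ccc(-c4cc(=O)c5c(O)cc(O)cc5o4)cc3)c(O)c21 | target

**Step count and risks**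

Total step count: 14. Longest linear sequence: 12 (steps 1 to 7, then 10 to 14); steps 8 and 9 form the second branch.

Steps most likely to fail:

1. Step 12. The acid set free may ionize the benzylic C2–O bond (loss of configuration, or cleavage to the cinnamic acid and phenol 10) or cleave benzyl ethers before the ring closes. The fallback reverses the order of bond formation and sets the stereocenter by catalysis once the ring exists. It sets out from 10: C-acetylation ortho to the free hydroxyl (AcOH, (CF3CO)2O, CH2Cl2; either ortho carbon gives the same product) would give 1-{2,4-bis(benzyloxy)-3-[4-(5,7-bis(benzyloxy)-4-oxo-4H-chromen-2-yl)phenoxy]-6-hydroxyphenyl}ethanone F1. Heating with N,N-dimethylformamide dimethyl acetal would give the enaminone F2, which closes under aqueous HCl to the 2-unsubstituted chromone F3. Asymmetric conjugate addition of [4-(benzyloxy)phenyl]boronic acid (Pd(OCOCF3)2, the t-BuPyOx enantiomer that gives 2S, NH4PF6, H2O, ClCH2CH2Cl, 60 °C) should leave the 2-aryl-substituted chromone of the apigenin half untouched and give the pentabenzyl flavanone F4. Hydrogenolysis under the conditions of step 14 brings the route back at 19.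

2. Step 10. The activated carbinol may be lost by elimination to the cinnamate, or inversion may be incomplete. The fallback forms the O1–C2 bond by strain-driven opening of a β-lactone instead. It sets out from 13: saponification (LiOH, THF/H2O) would give the hydroxy acid F5, and carboxyl activation (PhSO2Cl, pyridine, 0 °C) closes it with retention at carbon to the β-lactone F6. The sodium phenoxide of 10 (NaH, DMF, 0 °C) should open F6 at the benzylic C–O bond in an SN2 step with inversion, which gives acid 15 directly; the route is rejoined at 15 and step 11 is not needed.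

3. Step 14. Over-reduction may occur, either saturation of the flavone C2=C3 bond or hydrogenolytic opening of the flavanone C2–O1 bond. The fallback replaces hydrogenolysis by Lewis-acid debenzylation: BCl3 with pentamethylbenzene as cation scavenger, CH2Cl2, −78 °C. It sets out from 18 and comes back at 19 without a new compound.

**Further compounds**

F1 | step 12 | 1-{2,4-bis(benzyloxy)-3-[4-(5,7-bis(benzyloxy)-4-oxo-4H-chromen-2-yl)phenoxy]-6-hydroxyphenyl}ethanone | CC(=O)c1c(O)cc(OCc2ccccc2)c(Oc2ccc(-c3cc(=O)c4c(OCc5ccccc5)cc(OCc5ccccc5)cc4o3)cc2)c1OCc1ccccc1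
F2 | step 12 | (E)-1-{2,4-bis(benzyloxy)-3-[4-(5,7-bis(benzyloxy)-4-oxo-4H-chromen-2-yl)phenoxy]-6-hydroxyphenyl}-3-(dimethylamino)prop-2-en-1-one | CN(C)/C=C/C(=O)c1c(O)cc(OCc2ccccc2)c(Oc2ccc(-c3cc(=O)c4c(OCc5ccccc5)cc(OCc5ccccc5)cc4o3)cc2)c1OCc1ccccc1
F3 | step 12 | 5,7-bis(benzyloxy)-6-[4-(5,7-bis(benzyloxy)-4-oxo-4H-chromen-2-yl)phenoxy]-4H-chromen-4-one | O=c1ccoc2cc(OCc3ccccc3)c(Oc3ccc(-c4cc(=O)c5c(OCc6ccccc6)cc(OCc6ccccc6)cc5o4)cc3)c(OCc3ccccc3)c12
F4 | step 12 | (2S)-5,7-bis(benzyloxy)-2-[4-(benzyloxy)phenyl]-6-[4-(5,7-bis(benzyloxy)-4-oxo-4H-chromen-2-yl)phenoxy]-2,3-dihydro-4H-chromen-4-one | O=C1C[C@@H](c2ccc(OCc3ccccc3)cc2)Oc2cc(OCc3ccccc3)c(Oc3ccc(-c4cc(=O)c5c(OCc6ccccc6)cc(OCc6ccccc6)cc5o4)cc3)c(OCc3ccccc3)c21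
F5 | step 10 | (3R)-3-hydroxy-3-[4-(4,4,5,5-tetramethyl-1,3,2-dioxaborolan-2-yl)phenyl]propanoic acid | OC(=O)C[C@@H](O)c1ccc(B2OC(C)(C)C(C)(C)O2)cc1
F6 | step 10 | (4R)-4-[4-(4,4,5,5-tetramethyl-1,3,2-dioxaborolan-2-yl)phenyl]oxetan-2-one | O=C1C[C@H](c2ccc(B3OC(C)(C)C(C)(C)O3)cc2)O1
F0 | step 14 | none | none
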